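The numbers in the tables were computed for an exercise, and the scatter is random.

I decide to carry one number through this flask rather than any rate constant: the held-back level, the concentration of the charge not standing as J once forward and back rates are level. Their ratio is then one, so time drops out.

| flask | Z | remark | time |
|---|---|---|---|
| east | 0.10 mM | run made earlier |  |
| south-west | 0.40 mM | run made earlier |  |
| flask | 0.20 mM |  | 25 min |

- east (time / min: Z / %, J / %): 1.50: 26.8, 44.9; 2.50: 26.3, 45.6; 4.00: 26.9, 44.1; 6.00: 25.4, 45.9; 8.00: 26.9, 45.9; 12.0: 26.7, 44.5; 20.0: 25.1, 44.1
- south-west (time / min: Z / %, J / %): 1.50: 7.2, 84.7; 2.50: 6.4, 85.7; 4.00: 6.0, 85.8; 6.00: 7.2, 86.3; 8.00: 7.3, 86.3; 12.0: 6.8, 86.3; 20.0: 6.5, 86.1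

(each reading ± 0.5 percentage points)

1. the state of affairs at 25 min: stopped, and by what, or still going (all of Z has reacted / it is still moving / forward and back rates have come level)
2. how much of the Z has reacted by 25 min
3. how much J there is at 25 min, in percent of the Z charged
4. how much Q there is at 25 min, in percent of the Z charged

- what was read earlier has a scatter of 0.5 percentage points, one standard deviation
- a reading or a percentage of J counts all its forms, free or not
- the reaction counts as stopped when no species that holds the Z changes by six tenths of a point or more over the second half of the time

Which given numbers must I know well? Not the time: east J reads 44.9% at 1.50 min and 44.1% at 20.0 min, a change of 0.8 percentage points against a scatter of 0.5 points. The charge matters: at 20.0 min, J reads 44.1% in east and 86.1% in south-west. The readings matter unequally: one standard deviation in east J moves my flask J by 0.25 points, but in south-west J by 1 point, so I trust east. Its charge times its mean fraction not read as J gives the held-back level, 0.0550 mM; south-west reads 0.0565 mM. I assume that this level holds between these two charges, so from the east value I reckon J at 72.5% for the flask at 0.20 mM.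

The forecast, made from the same readings, says: forward and back rates have come level, conversion 86.8%, J 72.5%, Q 14.3%, holding that “J takes up all the excess”.

The flask gives forward and back rates have come level, conversion 86.8%, J 72.2%, Q 12.5%.

    Z ⇌ J (K = 0.950, k = 0.0450 /s)
    J ⇌ D (K = 0.150, k = 0.0780 /s)
    D ⇌ Z (k = 0.0990 /s)
    2 Z → L (k = 0.170 /M/s)
    J ⇌ Q (K = 1.00, k = 0.0960 /s)
    E ⇌ J, rate k6*(cs6 - [J]) while solid is left; crystals form when [J] > cs6 (solubility = 0.0250 mM, k = 3.30 /s)

This flask's held-back level comes to 0.0556 mM, and its Q plus D, 1.87%, makes 14.4%, beside the forecast's Q of 14.3%. The level read from east, 0.0550 mM, is above the 0.050 mM of Z charged to a neighbour flask, and at 25.0 min that neighbour holds E, the crystals, at 0%, with J at 31.1%. In the flask, the step between Z and dissolved J, taken alone and both ways together, has a relaxation half-life of 0.125 min, much shorter than the 25 min allowed. Z stands at 13.2% after 2.50 min and at 13.2% after 25.0 min.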